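Target cannot account for what the starting material loses: by 12.0 h the north-east run has lost 81.9% of its starting material, yet it shows 1.5% of target, so the rest of what was lost stands in forms not read.

| flask | starting material | reagent | protic impurity | temperature | remark | time |
|---|---|---|---|---|---|---|
| north-east | 3 mM | 50 mM | 6 mM | 25 °C | run made earlier |  |
| west | 15 mM | 50 mM | 6 mM | 40 °C | run made earlier |  |
| south-east | 20 mM | 65 mM | 6 mM | 25 °C | run made earlier |  |
| amber | 20 mM | 50.0 mM | 6.00 mM | 40 °C |  | 30 h |
| ochre | 5.0 mM | 80.0 mM | 6.00 mM | 40 °C |  | 30 h |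

| run | time / h | target / % | starting material / % |
|---|---|---|---|
| north-east | 2.00 | 0 | 56.5 |
| north-east | 5.00 | 0 | 31.2 |
| north-east | 8.00 | 0.9 | 22.5 |
| north-east | 12.0 | 1.5 | 18.1 |
| north-east | 20.0 | 3.0 | 14.7 |
| north-east | 25.0 | 3.8 | 13.8 |
| north-east | 30.0 | 4.6 | 11.7 |
| west | 2.00 | 0.9 | 25.8 |
| west | 4.00 | 3.6 | 22.2 |
| west | 6.00 | 6.8 | 19.8 |
| west | 8.00 | 7.1 | 18.4 |
| west | 10.0 | 11.1 | 16.5 |
| west | 12.0 | 12.9 | 15.6 |
| west | 15.0 | 15.8 | 15.1 |
| south-east | 3.00 | 0 | 44.8 |
| south-east | 5.00 | 0.2 | 31.3 |
| south-east | 8.00 | 0.6 | 23.1 |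
| south-east | 15.0 | 1.8 | 17.1 |
| south-east | 30.0 | 5.6 | 13.7 |

(readings scatter by 0.5 percentage points)

- the earlier runs were read with a standard deviation of 0.5 percentage points
- a reading or a percentage of target counts all its forms, free or not

- which of the two ends with the higher amount of target, in percent of the starting material charged ("neither" if they lie within 2 percentage points) (amber / ochre / neither)
- target at the end, in percent of the starting material charged, amber
- target at the end, in percent of the starting material charged, ochre

1. At 5.00 h the starting material reads 31.2% in the north-east run and 31.3% in the south-east run, although loading and reagent both differ between them, so these estimates are made in percent of the charge.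

2. After its lag, target rises by a share of the charge of 0.00168 h⁻¹ in the north-east run and 0.0115 h⁻¹ in the west run. Dividing the two removes time and gives a factor Θ = 6.81 for going from 25 °C to 40 °C, on the assumption that loading, 3 mM against 15 mM, does not count in percent terms.

3. Multiplying the last north-east reading by Θ puts amber at 31.3%.

4. The south-east slope over the north-east slope is 1.35, which would carry ochre to 53.8%. This is the weak link, since each slope rests on two small readings with a scatter of 0.5 percentage points.

5. Reforged, the link uses the summed target at 8.00 h, 15.0 h and 30.0 h, with the north-east value at 15.0 h interpolated to 2.06%. The south-east sum over the north-east sum is g = 1.06, again free of time, with loading again assumed not to count. The apparent reagent order n, the logarithm of that target ratio over the logarithm of the reagent ratio, reads 0.214, a figure that carries the scatter of those readings.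

6. This reckoning then puts ochre at 34.7%, above the estimate for amber by 3.4 points, more than the margin.

The forecast also says ochre, but with ochre higher than this reckoning, at 44% (32% to 56%) and amber at 31% (25% to 36%), using a “reagent factor about 1.5”.

The flask gives ochre, with amber at 27.6% and ochre at 32.0%.

    intermediate C → target (k = 1.20 × 10⁻⁵ s⁻¹, Ea = 116 kJ mol⁻¹)
    reagent + intermediate B ⇌ target (K = 54.0 L mol⁻¹, k = 0.00100 L mol⁻¹ s⁻¹, Ea = 70.0 kJ mol⁻¹, ΔH = −34.0 kJ mol⁻¹)
    starting material + protic impurity → quenched substrate (k = 0.00500 L mol⁻¹ s⁻¹, Ea = 50.0 kJ mol⁻¹)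
    starting material → intermediate B (k = 1.60 × 10⁻⁵ s⁻¹, Ea = 104 kJ mol⁻¹)
    starting material ⇌ intermediate A (K = 1.90, k = 5.00 × 10⁻⁴ s⁻¹, Ea = 99.0 kJ mol⁻¹, ΔH = −16.0 kJ mol⁻¹)
    reagent + intermediate A ⇌ intermediate C (K = 8.40 L mol⁻¹, k = 8.80 × 10⁻⁴ L mol⁻¹ s⁻¹, Ea = 82.0 kJ mol⁻¹, ΔH = −11.0 kJ mol⁻¹)
    crystals ⇌ target, rate k7*(cs7 - [target]) while solid is left; crystals form when [target] > cs7 (solubility = 7.60 mM, k = 3.00 × 10⁻⁴ s⁻¹)
    (constants at 40 °C)

In ochre, the turning of starting material and protic impurity into quenched substrate gives the starting material a half-life of 9.2 h at 30.0 h, shorter than the run. Quenched substrate in ochre stands at the end at 36.0% of the starting material charged, against 25.0% in amber. Target in ochre is 1.16 times that in amber, where n gave 1.11. Ochre with 200 mM of reagent and its other charges unchanged comes out at 38.9% by n, and that flask ends at 44.0%.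

The runs are simulated from invented constants; noise was put on by code.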